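## Retrosynthetic overview

1. The methylene bridge is cut last: the target comes from an (R)-configured prenyl trione monomer, the aromatic ketone 1-(2,4-dihydroxy-6-methoxyphenyl)butan-1-one, and one CH2 unit (Mannich / methylene-trione coupling).
2. The prenyl group comes from an allyl group by cross-metathesis.
3. Key C–C bond: the quaternary carbon–allyl bond. Iodine(III) oxidation turns the methyl-bearing ring carbon of 3-methylphlorobutyrophenone into an enolonium (phenoxenium) carbon, which is attacked by the nucleophilic carbon of an allylsilane; a chiral iodane sets the stereocentre.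
4. Both aryl ketones come from Friedel–Crafts butanoylation of 2-methylphloroglucinol and of 5-methoxyresorcinol.
5. No ring is built: both six-membered rings are bought as benzene polyols, and the left one is dearomatised in the key step.

Assumption: the target is taken exactly as the given SMILES (quaternary carbon R in the drawn enol tautomer); all dearomatised compounds are drawn in that tautomer unless stated.

Reagent of step 2 (adds no atoms, recovered, not numbered): ArI* = 2-iodo-1,3-bis{[1-oxo-1-(2,4,6-trimethylanilino)propan-2-yl]oxy}benzene, a lactate-derived C2-symmetric chiral iodoarene assumed to be commercially available; it is a single enantiomer, drawn without stereodescriptors here and in 5. SMILES: Ic1c(OC(C)C(=O)Nc2c(C)cc(C)cc2C)cccc1OC(C)C(=O)Nc1c(C)cc(C)cc1C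

## Route

Step 1
Reactants: 1 2-methylbenzene-1,3,5-triol (2-methylphloroglucinol), 2 butanoyl chloride
Product: 3 1-(2,4,6-trihydroxy-3-methylphenyl)butan-1-one
Conditions: AlCl3 (3 equiv), PhNO2/CH2Cl2, 0 °C → 50 °C; aq. HCl work-up
Reagents that add atoms: butanoyl chloride, CCCC(Cl)=O
Why: Friedel–Crafts acylation of the triply activated ring at one of its two equivalent free positions, the chelated aryl ketone being deactivated towards a second acylation; no stereocentre.

Step 2
Reactants: 3 1-(2,4,6-trihydroxy-3-methylphenyl)butan-1-one, 4 allyltrimethylsilane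
Product: 6 (4R)-2-butanoyl-3,5-dihydroxy-4-methyl-4-(prop-2-en-1-yl)cyclohexa-2,5-dien-1-one, via aryloxy-λ3-iodane 5 (not isolated)
Conditions: ArI* (1.05 equiv, the enantiomer that gives (4R)-6), mCPBA (1.0 equiv), AcOH, CH2Cl2, rt, 3 h (peracid fully consumed); then 3 (1.0 equiv), 4 (3 equiv), HFIP co-solvent, −40 → −20 °C
Reagents that add atoms: allyltrimethylsilane, C=CC[Si](C)(C)C
Why: Proposed new method: the most acidic hydroxyl of 3 (para to the ketone) displaces acetate on the chiral iodine(III) to give the O-bound iodane 5, whose ring is an enolonium (phenoxenium) equivalent, so the normally nucleophilic methyl-bearing ortho carbon is attacked by the nucleophilic γ-carbon of the allylsilane (SE2', β-silyl cation, loss of Me3Si+) as the aryl iodide departs, while the lactamide arms of the still-bound C2-symmetric iodane shield one ring face and set the quaternary centre as R; the closest known reaction types are the PhI(OAc)2/HFIP oxidative dearomative allylation of phenols with allylsilanes and the enantioselective phenol dearomatisations (ortho attack on an O-bound iodane) with this class of lactate-derived iodanes.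

Step 3
Reactants: 6 (4R)-2-butanoyl-3,5-dihydroxy-4-methyl-4-(prop-2-en-1-yl)cyclohexa-2,5-dien-1-one, 7 2-methylbut-2-ene
Product: 8 (4R)-2-butanoyl-3,5-dihydroxy-4-methyl-4-(3-methylbut-2-en-1-yl)cyclohexa-2,5-dien-1-one
Conditions: Hoveyda–Grubbs II (5 mol%), 2-methylbut-2-ene/CH2Cl2 (1:2), 40 °C, sealed tube
Reagents that add atoms: 2-methylbut-2-ene, CC=C(C)C
Why: Olefin cross-metathesis of the terminal allyl group with excess 2-methylbut-2-ene (propene lost) is the standard allyl-to-prenyl conversion and does not touch the all-carbon quaternary stereocentre.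

Step 4
Reactants: 9 5-methoxybenzene-1,3-diol (5-methoxyresorcinol), 2 butanoyl chloride
Product: 10 1-(2,4-dihydroxy-6-methoxyphenyl)butan-1-one
Conditions: AlCl3 (2.5 equiv), PhNO2/CH2Cl2, 0 °C → rt; aq. HCl work-up; chromatography
Reagents that add atoms: butanoyl chloride, CCCC(Cl)=O
Why: Friedel–Crafts acylation at the ring position flanked by OH and OMe (two equivalent such sites against one between the two hydroxyls), with the minor 2,6-dihydroxy-4-methoxy isomer removed by chromatography and the low temperature avoiding AlCl3 demethylation; no stereocentre.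

Step 5
Reactants: 8 (4R)-2-butanoyl-3,5-dihydroxy-4-methyl-4-(3-methylbut-2-en-1-yl)cyclohexa-2,5-dien-1-one, 11 N,N-dimethylmethyleneiminium iodide (Eschenmoser's salt), 10 1-(2,4-dihydroxy-6-methoxyphenyl)butan-1-one
Product: 14 (4R)-2-butanoyl-6-[(3-butanoyl-2,6-dihydroxy-4-methoxyphenyl)methyl]-3,5-dihydroxy-4-methyl-4-(3-methylbut-2-en-1-yl)cyclohexa-2,5-dien-1-one (CNP0285707.1), via Mannich base 12 (not isolated), via methylene trione 13 (not isolated)
Conditions: 11 (1.05 equiv), MeCN, 0 °C → rt, 1 h; then 10 (2 equiv), 70 °C
Reagents that add atoms: N,N-dimethylmethyleneiminium iodide, C[N+](C)=C.[I-]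
Why: Mannich reaction at the only free, strongly C–H acidic ring carbon of 8, then thermal loss of dimethylamine to the 2-methylene trione and Friedel–Crafts-type Michael addition of 10 through its most nucleophilic carbon between the two hydroxyls; the quaternary centre is not involved and keeps its configuration.

## Compound list

1 | 2-methylbenzene-1,3,5-triol | Cc1c(O)cc(O)cc1O | starting material
2 | butanoyl chloride | CCCC(Cl)=O | starting material
3 | 1-(2,4,6-trihydroxy-3-methylphenyl)butan-1-one | CCCC(=O)c1c(O)cc(O)c(C)c1O | intermediate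
4 | allyltrimethylsilane | C=CC[Si](C)(C)C | starting material
5 | aryloxy-λ3-iodane: 3 bound through its 4-oxygen to the acetoxy-iodine(III) of ArI* | CCCC(=O)c1c(O)cc(OI(OC(C)=O)c2c(OC(C)C(=O)Nc3c(C)cc(C)cc3C)cccc2OC(C)C(=O)Nc2c(C)cc(C)cc2C)c(C)c1O | intermediate (not isolated)
6 | (4R)-2-butanoyl-3,5-dihydroxy-4-methyl-4-(prop-2-en-1-yl)cyclohexa-2,5-dien-1-one | CCCC(=O)C1=C(O)[C@](C)(CC=C)C(O)=CC1=O | intermediate
7 | 2-methylbut-2-ene | CC=C(C)C | starting material
8 | (4R)-2-butanoyl-3,5-dihydroxy-4-methyl-4-(3-methylbut-2-en-1-yl)cyclohexa-2,5-dien-1-one | CCCC(=O)C1=C(O)[C@](C)(CC=C(C)C)C(O)=CC1=O | intermediate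
9 | 5-methoxybenzene-1,3-diol | COc1cc(O)cc(O)c1 | starting material
10 | 1-(2,4-dihydroxy-6-methoxyphenyl)butan-1-one | CCCC(=O)c1c(O)cc(O)cc1OC | intermediate
11 | N,N-dimethylmethyleneiminium iodide | C[N+](C)=C.[I-] | starting material
12 | (4R)-2-butanoyl-6-[(dimethylamino)methyl]-3,5-dihydroxy-4-methyl-4-(3-methylbut-2-en-1-yl)cyclohexa-2,5-dien-1-one (Mannich base) | CCCC(=O)C1=C(O)[C@](C)(CC=C(C)C)C(O)=C(CN(C)C)C1=O | intermediate (not isolated)
13 | (4S)-2-butanoyl-3-hydroxy-4-methyl-4-(3-methylbut-2-en-1-yl)-6-methylidenecyclohex-2-ene-1,5-dione (same spatial arrangement as 8; the descriptor changes only because the CIP priorities change) | CCCC(=O)C1=C(O)[C@](C)(CC=C(C)C)C(=O)C(=C)C1=O | intermediate (not isolated)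
14 | (4R)-2-butanoyl-6-[(3-butanoyl-2,6-dihydroxy-4-methoxyphenyl)methyl]-3,5-dihydroxy-4-methyl-4-(3-methylbut-2-en-1-yl)cyclohexa-2,5-dien-1-one | CCCC(=O)C1=C(O)[C@](C)(CC=C(C)C)C(O)=C(Cc2c(O)cc(OC)c(C(=O)CCC)c2O)C1=O | target

## Step count and risks

Total step count: 5. Longest linear sequence: 4 (steps 1, 2, 3, 5); step 4 is a one-step branch.

**Step 2 (most likely to fail).** Three things can go wrong:
- The silane, or the iodine itself, may bond at the free ring C–H carbon instead of the methyl-bearing carbon. This gives the aromatic 5-allyl ketone, which is removed by NaHCO3 extraction because only the trione 6 is acidic enough to go into the aqueous layer.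
- Product 6 still has an oxidisable C–H, so the iodane is kept at no more than 1.0 equiv.
- The level and the sense of asymmetric induction are unproven. The configuration of 6 must be confirmed (ECD or X-ray of a derivative); the iodane enantiomer that leads to (4R)-6 is assigned in this way from a test reaction.

Fallback, setting out from 3: allylate the phenolate in the normal polarity sense (NaOMe, allyl bromide, MeOH, 0 °C) to give racemic 2-butanoyl-3,5-dihydroxy-4-methyl-4-(prop-2-en-1-yl)cyclohexa-2,5-dien-1-one F1, freed from the aromatic C-allyl by-product by bicarbonate extraction. Resolve F1 by preparative chiral SFC and take the R enantiomer; the route is rejoined at 6.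

**Step 5.** The aromatic partner 10 may react through the carbon between OH and OMe, giving the isomeric benzyl pattern. The methylene trione 13 may also dimerise; pre-forming 12 and using excess 10 limit this. Fallback, setting out from 10: place the bridge carbon on the aromatic partner first by Vilsmeier–Haack formylation (POCl3, DMF, then water) to 3-butanoyl-2,6-dihydroxy-4-methoxybenzaldehyde F2, whose regiochemistry is secured by NMR on cheap material. Then join F2 to 8 by organocatalytic reductive alkylation (L-proline cat., diethyl 2,6-dimethyl-1,4-dihydropyridine-3,5-dicarboxylate, CH2Cl2, rt: Knoevenagel condensation and in-situ conjugate reduction). This comes back to the route at 14.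

**Step 4.** Acylation between the two hydroxyls gives the unwanted 2,6-dihydroxy-4-methoxy ketone, and AlCl3 can cleave the ortho methyl ether. Fallback, setting out from 2: acylate commercial phloroglucinol (AlCl3, PhNO2) to 1-(2,4,6-trihydroxyphenyl)butan-1-one F3. Protect the two non-chelated hydroxyls (MOMCl, iPr2NEt, CH2Cl2) to give 1-[2-hydroxy-4,6-bis(methoxymethoxy)phenyl]butan-1-one F4. Methylate the remaining chelated hydroxyl (MeI, K2CO3, acetone, reflux) to 1-[2-methoxy-4,6-bis(methoxymethoxy)phenyl]butan-1-one F5, and remove the MOM groups (HCl, MeOH). This comes back to the route at 10 with the methoxy position fixed unambiguously.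

## Further compounds

F1 | step 2 | racemic 2-butanoyl-3,5-dihydroxy-4-methyl-4-(prop-2-en-1-yl)cyclohexa-2,5-dien-1-one | CCCC(=O)C1=C(O)C(C)(CC=C)C(O)=CC1=O
F2 | step 5 | 3-butanoyl-2,6-dihydroxy-4-methoxybenzaldehyde | CCCC(=O)c1c(OC)cc(O)c(C=O)c1O
F3 | step 4 | 1-(2,4,6-trihydroxyphenyl)butan-1-one | CCCC(=O)c1c(O)cc(O)cc1O
F4 | step 4 | 1-[2-hydroxy-4,6-bis(methoxymethoxy)phenyl]butan-1-one | CCCC(=O)c1c(O)cc(OCOC)cc1OCOC
F5 | step 4 | 1-[2-methoxy-4,6-bis(methoxymethoxy)phenyl]butan-1-one | CCCC(=O)c1c(OC)cc(OCOC)cc1OCOC
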